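The pyranone (ring C) is disconnected at O1–C8a, C4–C4a and O1–C2. Ring A has C8a (bearing O1) next to C4a (bearing the C4 carbonyl), and C4a is flanked by the 5-OMe: exactly the polarity of 3,5-dimethoxybenzyne, which takes an O-nucleophile at the carbon remote from OMe and an acyl group at the carbon beside it. In one operation the aryne is to insert into the C(acyl)–O bond of a 2-aryl-3-methoxyacrylate, and the liberated phenoxide closes ring C by addition–elimination at C2. The precursors are a 2-silylaryl triflate (ring A) and (E)-2-[3,4-bis(prenyloxy)phenyl]-3-methoxyacrylic acid, which already holds ring B, C2, C3 and C4 at the chromone oxidation level.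

Key step: step 7

Remark: prenyl stands for 3-methylbut-2-en-1-yl; the target has no stereocentre, and the E geometry of the enol ether is the expected outcome but is not required, because ring closure at C2 erases it.

Step 1
Reactants: 1 3,5-dimethoxyphenol
Product: 2 3,5-dimethoxyphenyl N-isopropylcarbamate
Conditions: i-PrNCO (1.3 equiv), Et3N (0.2 equiv), CH2Cl2, rt
Reagents that add atoms: isopropyl isocyanate, CC(C)N=C=O
Why: Amine-catalysed addition of the phenol O–H across the isocyanate (carbamoylation) should be clean and installs a strong directing group that can later be removed without acid or fluoride.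

Step 2
Reactants: 2 3,5-dimethoxyphenyl N-isopropylcarbamate
Product: 6 3,5-dimethoxy-2-(trimethylsilyl)phenyl N-isopropylcarbamate, via N-silyl carbamate 3 (not isolated), via aryllithium 4 (not isolated), via bis-silyl carbamate 5 (not isolated)
Conditions: TMSOTf (1.1 equiv), TMEDA (1.1 equiv), Et2O, 0 °C to rt; n-BuLi (2.2 equiv), TMEDA (2.2 equiv), −78 °C; TMSCl (4 equiv), −78 °C to rt; aq NaHSO4
Reagents that add atoms: chlorotrimethylsilane, C[Si](C)(C)Cl
Why: Directed ortho-metalation: transient N-silylation removes the acidic N–H, the O-carbamate then steers lithiation to C2, where the neighbouring 3-OMe cooperates, in preference to C4 between the two weaker methoxy directors, and TMSCl traps the aryllithium before the N–Si bond is hydrolysed on work-up.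

Step 3
Reactants: 6 3,5-dimethoxy-2-(trimethylsilyl)phenyl N-isopropylcarbamate
Product: 8 3,5-dimethoxy-2-(trimethylsilyl)phenyl trifluoromethanesulfonate, via silylphenol 7 (not isolated)
Conditions: DBU (1.5 equiv), Et2NH (1.2 equiv), MeCN, 40 °C; then PhNTf2 (1.5 equiv), rt
Reagents that add atoms: N-phenylbis(trifluoromethanesulfonimide), O=S(=O)(N(c1ccccc1)S(=O)(=O)C(F)(F)F)C(F)(F)F
Why: E1cB cleavage of the N-monoalkyl carbamate (the expelled isopropyl isocyanate is scavenged by Et2NH) frees the phenoxide, which is O-sulfonylated in the same pot by the mild triflyl donor PhNTf2 without disturbing the C–Si bond.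

Step 4
Reactants: 9 methyl 2-(3,4-dihydroxyphenyl)acetate; 10 prenyl bromide (1-bromo-3-methylbut-2-ene)
Product: 11 methyl 2-[3,4-bis(3-methylbut-2-enyloxy)phenyl]acetate
Conditions: 10 (2.4 equiv), K2CO3 (3 equiv), acetone, reflux
Reagents that add atoms: none
Why: Double Williamson etherification of the catechol with the reactive allylic bromide under weak base should proceed by SN2 at oxygen and leave the methyl ester untouched.

Step 5
Reactants: 11 methyl 2-[3,4-bis(3-methylbut-2-enyloxy)phenyl]acetate; 12 methyl formate
Product: 14 methyl (E)-2-[3,4-bis(3-methylbut-2-enyloxy)phenyl]-3-methoxyprop-2-enoate, via sodium enolate 13 (not isolated)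
Conditions: NaH (2.5 equiv), 12 (5 equiv), THF–DMF, 0 °C to rt; then Me2SO4 (3 equiv), 0 °C to rt; aq NH3 quench
Reagents that add atoms: dimethyl sulfate, COS(=O)(=O)OC
Why: Crossed Claisen condensation with the non-enolisable formate is driven by formation of the stabilised formyl-ester enolate, and the hard electrophile dimethyl sulfate in a dipolar aprotic medium should alkylate that enolate on oxygen to give the push–pull enol ether, the E isomer being expected to predominate.

Step 6
Reactants: 14 methyl (E)-2-[3,4-bis(3-methylbut-2-enyloxy)phenyl]-3-methoxyprop-2-enoate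
Product: 16 (E)-2-[3,4-bis(3-methylbut-2-enyloxy)phenyl]-3-methoxyprop-2-enoic acid, via lithium carboxylate 15 (not isolated)
Conditions: LiOH·H2O (3 equiv), THF–MeOH–H2O, 50 °C; then cold 0.5 M HCl to pH 4, 0 °C, immediate extraction
Reagents that add atoms: lithium hydroxide monohydrate, [Li+].[OH-].O
Why: Saponification (acyl–oxygen cleavage by hydroxide) should hydrolyse the ester while the methoxy-donated C3 resists conjugate attack, and cold, mild acidification should spare the enol ether and the prenyl ethers.

Step 7
Reactants: 16 (E)-2-[3,4-bis(3-methylbut-2-enyloxy)phenyl]-3-methoxyprop-2-enoic acid; 8 3,5-dimethoxy-2-(trimethylsilyl)phenyl trifluoromethanesulfonate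
Product: 22 Glabrescione B, via caesium carboxylate 17 (not isolated), via 3,5-dimethoxybenzyne 18 (not isolated), via aryl anion 19 (not isolated), via acylphenoxide 20 (not isolated), via chromanone enolate 21 (not isolated)
Conditions: Cs2CO3 (0.5 equiv), MeOH, rt, evaporation, PhMe azeotrope, vacuum; then CsF (4 equiv), 8 (1.6 equiv), anhydrous THF, sealed tube, 100 °C; aq NH4Cl
Reagents that add atoms: none
Why: Proposed new method: fluoride removes the silyl group of 8 with loss of triflate and releases aryne 18 slowly (CsF is sparingly soluble in THF); a carboxylate oxygen of 17 adds to the aryne carbon remote from the 3-OMe, giving aryl anion 19 beside that methoxy group, and 19 attacks its own ester carbonyl through a four-membered transition state that opens to acylphenoxide 20, a net insertion of the aryne into the C(acyl)–O bond (a 1,3 O-to-C acyl migration of the anionic Fries kind) that forms O1–C8a and C4–C4a. Ring C, the only ring closed, then forms by 6-endo-trig oxa-Michael addition of the phenoxide of 20 to the β-methoxy enone (O1–C2), and enolate 21 expels methoxide by E1cB to give the chromone, so no stereocentre survives and none needs control. The closest known reaction type is the CsF-promoted insertion of arynes from silylaryl triflates into carboxylic acids to give ortho-hydroxyaryl ketones, which close in the same pot to 4-chromanones from acrylic acids and to flavones from arylpropiolic acids; a 3-alkoxy-2-arylacrylic acid giving an isoflavone in this way has not been shown. Regioselectivity on the unsymmetrical aryne is needed and is secured by the 3-OMe group, whose inductive effect and distortion of the triple bond send the oxygen nucleophile to the distal carbon (future C8a) and the acyl group to the carbon beside OMe (future C4a). Carbonyl attack by 19 must also beat protonation, conjugate attack at C3 (which would lead to a 3-arylcoumarin) and ene reaction of 18 with the prenyl alkenes, which the proton-free caesium salt, the short reach of the in-plane aryl anion to the adjacent ester carbonyl and the low standing concentration of aryne should ensure. Because C2 already sits at the formyl oxidation level and carries methoxide as a nucleofuge, the chromone should arise without any later one-carbon insertion or dehydrogenation.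

Compound list
1 | 3,5-dimethoxyphenol | COc1cc(O)cc(OC)c1 | starting material
2 | 3,5-dimethoxyphenyl N-isopropylcarbamate | COc1cc(OC(=O)NC(C)C)cc(OC)c1 | intermediate
3 | 3,5-dimethoxyphenyl N-isopropyl-N-(trimethylsilyl)carbamate | COc1cc(OC(=O)N(C(C)C)[Si](C)(C)C)cc(OC)c1 | intermediate
4 | 2-lithio-3,5-dimethoxyphenyl N-isopropyl-N-(trimethylsilyl)carbamate | COc1cc(OC)c([Li])c(OC(=O)N(C(C)C)[Si](C)(C)C)c1 | intermediate
5 | 3,5-dimethoxy-2-(trimethylsilyl)phenyl N-isopropyl-N-(trimethylsilyl)carbamate | COc1cc(OC)c([Si](C)(C)C)c(OC(=O)N(C(C)C)[Si](C)(C)C)c1 | intermediate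
6 | 3,5-dimethoxy-2-(trimethylsilyl)phenyl N-isopropylcarbamate | COc1cc(OC)c([Si](C)(C)C)c(OC(=O)NC(C)C)c1 | intermediate
7 | 3,5-dimethoxy-2-(trimethylsilyl)phenol (held in the flask as its DBU-H+ phenoxide) | COc1cc(O)c([Si](C)(C)C)c(OC)c1 | intermediate
8 | 3,5-dimethoxy-2-(trimethylsilyl)phenyl trifluoromethanesulfonate | COc1cc(OC)c([Si](C)(C)C)c(OS(=O)(=O)C(F)(F)F)c1 | intermediate
9 | methyl 2-(3,4-dihydroxyphenyl)acetate | COC(=O)Cc1ccc(O)c(O)c1 | starting material
10 | prenyl bromide (1-bromo-3-methylbut-2-ene) | CC(C)=CCBr | starting material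
11 | methyl 2-[3,4-bis(3-methylbut-2-enyloxy)phenyl]acetate | COC(=O)Cc1ccc(OCC=C(C)C)c(OCC=C(C)C)c1 | intermediate
12 | methyl formate | COC=O | starting material
13 | sodium enolate of methyl 2-[3,4-bis(3-methylbut-2-enyloxy)phenyl]-3-oxopropanoate (enolate geometry mobile) | [Na+].[O-]C=C(C(=O)OC)c1ccc(OCC=C(C)C)c(OCC=C(C)C)c1 | intermediate
14 | methyl (E)-2-[3,4-bis(3-methylbut-2-enyloxy)phenyl]-3-methoxyprop-2-enoate | CO/C=C(/C(=O)OC)c1ccc(OCC=C(C)C)c(OCC=C(C)C)c1 | intermediate
15 | lithium (E)-2-[3,4-bis(3-methylbut-2-enyloxy)phenyl]-3-methoxyprop-2-enoate | [Li+].CO/C=C(/C(=O)[O-])c1ccc(OCC=C(C)C)c(OCC=C(C)C)c1 | intermediate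
16 | (E)-2-[3,4-bis(3-methylbut-2-enyloxy)phenyl]-3-methoxyprop-2-enoic acid | CO/C=C(/C(=O)O)c1ccc(OCC=C(C)C)c(OCC=C(C)C)c1 | intermediate
17 | caesium (E)-2-[3,4-bis(3-methylbut-2-enyloxy)phenyl]-3-methoxyprop-2-enoate | [Cs+].CO/C=C(/C(=O)[O-])c1ccc(OCC=C(C)C)c(OCC=C(C)C)c1 | intermediate
18 | 3,5-dimethoxybenzyne (1,2-didehydro-3,5-dimethoxybenzene) | COC1=CC(OC)=CC#C1 | intermediate
19 | caesium 2-{[(E)-2-[3,4-bis(3-methylbut-2-enyloxy)phenyl]-3-methoxyprop-2-enoyl]oxy}-4,6-dimethoxybenzen-1-ide (carbanion between the ester oxygen and a methoxy group) | [Cs+].CO/C=C(/C(=O)Oc1[c-]c(OC)cc(OC)c1)c1ccc(OCC=C(C)C)c(OCC=C(C)C)c1 | intermediate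
20 | caesium 2-{(E)-2-[3,4-bis(3-methylbut-2-enyloxy)phenyl]-3-methoxyprop-2-enoyl}-3,5-dimethoxyphenolate | [Cs+].CO/C=C(/C(=O)c1c([O-])cc(OC)cc1OC)c1ccc(OCC=C(C)C)c(OCC=C(C)C)c1 | intermediate
21 | caesium 3-[3,4-bis(3-methylbut-2-enyloxy)phenyl]-2,5,7-trimethoxy-2H-chromen-4-olate (racemic at C2) | [Cs+].COC1Oc2cc(OC)cc(OC)c2C([O-])=C1c1ccc(OCC=C(C)C)c(OCC=C(C)C)c1 | intermediate
22 | Glabrescione B, 3-[3,4-bis(3-methylbut-2-enyloxy)phenyl]-5,7-dimethoxy-4H-chromen-4-one | COc1cc(OC)c2c(=O)c(-c3ccc(OCC=C(C)C)c(OCC=C(C)C)c3)coc2c1 | target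

Total step count: 7.
Longest linear sequence: 4 steps (1 to 2 to 6 to 8 to 22; equally 9 to 11 to 14 to 16 to 22).

Steps most likely to fail

Step 7 (the step that goes beyond known chemistry). What may go wrong: the sequence may stop at the aryl ester, either because the aryl anion is quenched before acyl transfer or because the transfer is slow beside the ortho-methoxy group. The aryne may also be drained by ene reaction with the prenyl alkenes or by the released methoxide. The fallback uses known chemistry, sets out from 1, 9 and 10 and comes back to the route at 22. Ester 9 is hydrolysed in refluxing aqueous HCl to 2-(3,4-dihydroxyphenyl)acetic acid F1. This acid acylates phenol 1 ortho to its hydroxyl group in BF3·OEt2 at about 85 °C (Friedel–Crafts/Fries-type acylation) to give the deoxybenzoin 2-(3,4-dihydroxyphenyl)-1-(2-hydroxy-4,6-dimethoxyphenyl)ethan-1-one F2. One-carbon insertion and ring closure with DMF, BF3·OEt2 and MsCl (Vilsmeier-type formylation of the activated methylene, then cyclodehydration) should give 3-(3,4-dihydroxyphenyl)-5,7-dimethoxy-4H-chromen-4-one F3. Its two free phenols are then etherified with 10 and K2CO3 in acetone to give 22, so the acid-sensitive prenyl ethers are introduced only after all Lewis-acidic operations.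

Step 2. What may go wrong: metalation at C4 between the two methoxy groups, or incomplete N-silylation followed by base-induced loss of the carbamate as isocyanate. The fallback sets out from 1 and comes back at 8. Amine-catalysed ortho-selective bromination (NBS, catalytic i-Pr2NH, CH2Cl2, 0 °C) should give 2-bromo-3,5-dimethoxyphenol F4. Silylation with HMDS (neat, 80 °C) gives (2-bromo-3,5-dimethoxyphenoxy)trimethylsilane F5. Bromine–lithium exchange with n-BuLi in THF at −100 °C triggers a retro-Brook 1,3 O-to-C silyl shift to lithium 3,5-dimethoxy-2-(trimethylsilyl)phenoxide F6, which is trapped in the same flask with Tf2O to give 8.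

Step 6. What may go wrong: hydroxide may add at C3 and displace methoxide, which leads through the formyl acid to deformylation, or the enol ether may hydrolyse during acidification. The fallback replaces the methyl ester by one that is cleaved under neutral conditions; it sets out from 11 and comes back at 16. Base-catalysed transesterification (catalytic NaH in allyl alcohol, rt) gives allyl 2-[3,4-bis(3-methylbut-2-enyloxy)phenyl]acetate F7. Claisen formylation with allyl formate and NaH in THF–DMF gives the sodium enolate of allyl 2-[3,4-bis(3-methylbut-2-enyloxy)phenyl]-3-oxopropanoate F8, which is O-methylated in the same flask with Me2SO4 to allyl (E)-2-[3,4-bis(3-methylbut-2-enyloxy)phenyl]-3-methoxyprop-2-enoate F9. Tsuji–Trost deallylation with catalytic Pd(PPh3)4 (zerovalent palladium) and morpholine in THF at rt gives morpholinium (E)-2-[3,4-bis(3-methylbut-2-enyloxy)phenyl]-3-methoxyprop-2-enoate F10. The aryl prenyl ethers should ionise far more slowly than the allyl ester. A cold aqueous NaH2PO4 wash then liberates 16.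

Further compounds
F1 | step 7 | 2-(3,4-dihydroxyphenyl)acetic acid | OC(=O)Cc1ccc(O)c(O)c1
F2 | step 7 | 2-(3,4-dihydroxyphenyl)-1-(2-hydroxy-4,6-dimethoxyphenyl)ethan-1-one | COc1cc(O)c(C(=O)Cc2ccc(O)c(O)c2)c(OC)c1
F3 | step 7 | 3-(3,4-dihydroxyphenyl)-5,7-dimethoxy-4H-chromen-4-one | COc1cc(OC)c2c(=O)c(-c3ccc(O)c(O)c3)coc2c1
F4 | step 2 | 2-bromo-3,5-dimethoxyphenol | COc1cc(O)c(Br)c(OC)c1
F5 | step 2 | (2-bromo-3,5-dimethoxyphenoxy)trimethylsilane | COc1cc(O[Si](C)(C)C)c(Br)c(OC)c1
F6 | step 2 | lithium 3,5-dimethoxy-2-(trimethylsilyl)phenoxide | [Li+].COc1cc([O-])c([Si](C)(C)C)c(OC)c1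
F7 | step 6 | allyl 2-[3,4-bis(3-methylbut-2-enyloxy)phenyl]acetate | C=CCOC(=O)Cc1ccc(OCC=C(C)C)c(OCC=C(C)C)c1
F8 | step 6 | sodium enolate of allyl 2-[3,4-bis(3-methylbut-2-enyloxy)phenyl]-3-oxopropanoate (enolate geometry mobile) | [Na+].[O-]C=C(C(=O)OCC=C)c1ccc(OCC=C(C)C)c(OCC=C(C)C)c1
F9 | step 6 | allyl (E)-2-[3,4-bis(3-methylbut-2-enyloxy)phenyl]-3-methoxyprop-2-enoate | CO/C=C(/C(=O)OCC=C)c1ccc(OCC=C(C)C)c(OCC=C(C)C)c1
F10 | step 6 | morpholinium (E)-2-[3,4-bis(3-methylbut-2-enyloxy)phenyl]-3-methoxyprop-2-enoate | CO/C=C(/C(=O)[O-])c1ccc(OCC=C(C)C)c(OCC=C(C)C)c1.C1COCC[NH2+]1
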